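**Plan**
- Retrosynthesis: the C7–allyl bond is cut back to a formyl group (through CH2Br and CH2OH). Next the aryl ether bond O4–C4a of the dioxane ring is cut, then the benzylic ether bond O1–C2, and last the C2–C3 unit to a Z-alkene made from an aryl aldehyde.
- Enabling feature: in the benzodioxane (O1, C2 aryl, C3 methyl, O4, C4a, C5–C8, C8a) the allyl-bearing carbon C7 is para to C4a. A formyl group at C7 therefore activates a C4a–F bond for displacement by the C3 alkoxide.
- Forward: Wittig olefination, epoxidation, phenoxide opening of the epoxide (joins the two arenes through O1–C2), SNAr closure of the only new ring, then CHO to CH2OH to CH2Br to allyl.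
- Stereochemistry: both centres come from the catalyst-controlled epoxidation of the Z-alkene (2R,3S cis-epoxide). SN2 inversion at the benzylic carbon turns the cis-epoxide into the threo ether and hence the trans (2R,3R) ring; no later step touches either centre.

Key step: step 4

Remark on numbering: the benzodioxane locants above are used for all names; in them the target is the trans (2R,3R) compound with the allyl group on C7.
Assumption: the (S,S)-configured salen complex of trivalent manganese is taken to epoxidise the Z-propenyl arene with the same facial sense as (Z)-1-phenylpropene and indene, giving the 2R,3S cis-epoxide; this sense would be confirmed on the epoxide before it is carried on.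

Step 1
Reactants: 1 3,4,5-trimethoxybenzaldehyde; 2 ethyltriphenylphosphonium bromide
Product: 4 (Z)-1,2,3-trimethoxy-5-(prop-1-en-1-yl)benzene, via ethylidenetriphenylphosphorane 3 (not isolated)
Conditions: 2, NaN(SiMe3)2, THF, 0 °C; then 1, −78 °C to rt
Reagents that add atoms: none
Why: Wittig olefination with a non-stabilised ylide under lithium-free, kinetically controlled conditions should proceed through the cis-oxaphosphetane and favour the Z-alkene.

Step 2
Reactants: 4 (Z)-1,2,3-trimethoxy-5-(prop-1-en-1-yl)benzene
Product: 5 (2R,3S)-2-methyl-3-(3,4,5-trimethoxyphenyl)oxirane (cis-epoxide)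
Conditions: (S,S)-[N,N'-bis(3,5-di-tert-butylsalicylidene)cyclohexane-1,2-diaminato]MnCl (4 mol %), 4-phenylpyridine N-oxide (0.2 equiv), aq NaOCl (pH 11.3), CH2Cl2, 0 °C
Reagents that add atoms: sodium hypochlorite, [Na+].[O-]Cl
Why: Jacobsen epoxidation works best on Z-configured aryl-conjugated alkenes, so the (S,S)-ligand should set both stereocentres at once by catalyst control of the alkene face, while the N-oxide additive and low temperature should limit leakage of the radical intermediate to the trans-epoxide.

Step 3
Reactants: 5 (2R,3S)-2-methyl-3-(3,4,5-trimethoxyphenyl)oxirane; 6 4-fluoro-3-hydroxybenzaldehyde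
Product: 7 4-fluoro-3-{[(1R,2R)-2-hydroxy-1-(3,4,5-trimethoxyphenyl)propyl]oxy}benzaldehyde
Conditions: 6 (1.5 equiv), K2CO3 (0.3 equiv), DMF, 80 °C
Reagents that add atoms: none
Why: Base-catalysed SN2 opening of an aryl epoxide by a phenoxide should occur at the electronically activated benzylic carbon (both epoxide carbons are secondary) with inversion there (S in 5 becomes R in 7, the carbinol carbon stays R), and the excess phenol keeps the new secondary alcohol protonated so that it does not yet cyclise.

Step 4
Reactants: 7 4-fluoro-3-{[(1R,2R)-2-hydroxy-1-(3,4,5-trimethoxyphenyl)propyl]oxy}benzaldehyde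
Product: 8 (2R,3R)-3-methyl-2-(3,4,5-trimethoxyphenyl)-2,3-dihydro-1,4-benzodioxine-7-carbaldehyde (trans)
Conditions: Cs2CO3 (2 equiv), DMSO (0.02 M), 80 °C, under argon
Reagents that add atoms: none
Why: Deprotonation of the C3 hydroxyl gives an alkoxide that adds to C4a, the fluorine-bearing carbon para to the formyl group, forming a Meisenheimer complex whose charge is delocalised onto the formyl oxygen, and loss of fluoride restores the arene (addition–elimination SNAr). The closest known reaction type is the intramolecular etherification of 4-fluorobenzaldehyde-type aryl fluorides by tethered alkoxides. The 1,4-dioxane ring is closed by 6-exo-trig attack of O4 on C4a, the chain O4–C3–C2–O1–C8a being already in place. No stereocentre is formed, and C2 and C3 keep their R configurations because neither sp3 C–O bond is broken and neither C–H is acidic enough to epimerise under carbonate. The step needs O4 to bond to C4a and not to C8a (ipso attack and a Smiles-type shift would exchange the two oxygen positions); this is secured because only C4a carries a leaving group para to the formyl group while C8a is meta to it, and dilution keeps the substitution intramolecular while alkoxide addition to the formyl group is reversible.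

Step 5
Reactants: 8 (2R,3R)-3-methyl-2-(3,4,5-trimethoxyphenyl)-2,3-dihydro-1,4-benzodioxine-7-carbaldehyde
Product: 9 [(2R,3R)-3-methyl-2-(3,4,5-trimethoxyphenyl)-2,3-dihydro-1,4-benzodioxin-7-yl]methanol
Conditions: NaBH4, MeOH/THF, 0 °C
Reagents that add atoms: none
Why: Borohydride reduction of an aryl aldehyde to the benzylic alcohol is chemoselective, and the ethers and both stereocentres are inert to it.

Step 6
Reactants: 9 [(2R,3R)-3-methyl-2-(3,4,5-trimethoxyphenyl)-2,3-dihydro-1,4-benzodioxin-7-yl]methanol
Product: 10 (2R,3R)-7-(bromomethyl)-3-methyl-2-(3,4,5-trimethoxyphenyl)-2,3-dihydro-1,4-benzodioxine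
Conditions: CBr4, PPh3, CH2Cl2, 0 °C; short silica plug, used at once
Reagents that add atoms: carbon tetrabromide, BrC(Br)(Br)Br
Why: The Appel reaction converts the primary benzylic alcohol into the bromide by SN2 displacement on the alkoxyphosphonium ion under neutral conditions, which spares the benzylic C2–O1 ether.

Step 7
Reactants: 10 (2R,3R)-7-(bromomethyl)-3-methyl-2-(3,4,5-trimethoxyphenyl)-2,3-dihydro-1,4-benzodioxine
Product: 11 (2R,3R)-3-methyl-7-(prop-2-en-1-yl)-2-(3,4,5-trimethoxyphenyl)-2,3-dihydro-1,4-benzodioxine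
Conditions: CH2=CHMgBr (1.5 equiv), CuI (10 mol %), THF, −30 to 0 °C
Reagents that add atoms: vinylmagnesium bromide, C=C[Mg]Br
Why: Copper-catalysed cross-coupling of a benzylic bromide with a vinyl Grignard reagent is an established way to allylarenes, and the remote stereocentres and ethers are not affected at low temperature.

**Compound list**
1 | 3,4,5-trimethoxybenzaldehyde | COc1cc(C=O)cc(OC)c1OC | starting material
2 | ethyltriphenylphosphonium bromide | CC[P+](c1ccccc1)(c1ccccc1)c1ccccc1.[Br-] | starting material
3 | ethylidenetriphenylphosphorane | CC=P(c1ccccc1)(c1ccccc1)c1ccccc1 | intermediate (not isolated)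
4 | (Z)-1,2,3-trimethoxy-5-(prop-1-en-1-yl)benzene | C/C=C\c1cc(OC)c(OC)c(OC)c1 | intermediate
5 | (2R,3S)-2-methyl-3-(3,4,5-trimethoxyphenyl)oxirane | C[C@H]1O[C@H]1c1cc(OC)c(OC)c(OC)c1 | intermediate
6 | 4-fluoro-3-hydroxybenzaldehyde | O=Cc1ccc(F)c(O)c1 | starting material
7 | 4-fluoro-3-{[(1R,2R)-2-hydroxy-1-(3,4,5-trimethoxyphenyl)propyl]oxy}benzaldehyde | O=Cc1ccc(F)c(O[C@H](c2cc(OC)c(OC)c(OC)c2)[C@@H](C)O)c1 | intermediate
8 | (2R,3R)-3-methyl-2-(3,4,5-trimethoxyphenyl)-2,3-dihydro-1,4-benzodioxine-7-carbaldehyde | O=Cc1ccc2c(c1)O[C@H](c1cc(OC)c(OC)c(OC)c1)[C@@H](C)O2 | intermediate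
9 | [(2R,3R)-3-methyl-2-(3,4,5-trimethoxyphenyl)-2,3-dihydro-1,4-benzodioxin-7-yl]methanol | OCc1ccc2c(c1)O[C@H](c1cc(OC)c(OC)c(OC)c1)[C@@H](C)O2 | intermediate
10 | (2R,3R)-7-(bromomethyl)-3-methyl-2-(3,4,5-trimethoxyphenyl)-2,3-dihydro-1,4-benzodioxine | BrCc1ccc2c(c1)O[C@H](c1cc(OC)c(OC)c(OC)c1)[C@@H](C)O2 | intermediate
11 | (2R,3R)-3-methyl-7-(prop-2-en-1-yl)-2-(3,4,5-trimethoxyphenyl)-2,3-dihydro-1,4-benzodioxine | C=CCc1ccc2c(c1)O[C@H](c1cc(OC)c(OC)c(OC)c1)[C@@H](C)O2 | target

Total step count: 7. Longest linear sequence: 7 steps (1 to 11; phenol 6 enters at step 3).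

**Steps most likely to fail**

Step 3. The phenoxide may attack the methyl-bearing epoxide carbon, the benzylic C–O bond may partly ionise before attack so that inversion is eroded, or the fluorophenol may condense with itself by intermolecular SNAr before it opens the epoxide. The fallback forms the O1–C2 bond by Mitsunobu etherification of a chiral-pool alcohol in which only the benzylic carbon can react; it sets out from phenol 6 and comes back at 7.
- Commercial methyl (R)-lactate (C[C@@H](O)C(=O)OC) is protected with 4-methoxybenzyl 2,2,2-trichloroacetimidate and catalytic camphorsulfonic acid to give methyl (R)-2-[(4-methoxybenzyl)oxy]propanoate F1.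
- MeNHOMe·HCl and iPrMgCl convert it into (R)-N-methoxy-2-[(4-methoxybenzyl)oxy]-N-methylpropanamide F2.
- 3,4,5-Trimethoxyphenylmagnesium bromide, made from commercial 5-bromo-1,2,3-trimethoxybenzene and Mg, should give (R)-2-[(4-methoxybenzyl)oxy]-1-(3,4,5-trimethoxyphenyl)propan-1-one F3.
- Chelation-controlled reduction with Zn(BH4)2 in Et2O at −20 °C should give the anti alcohol (1S,2R)-2-[(4-methoxybenzyl)oxy]-1-(3,4,5-trimethoxyphenyl)propan-1-ol F4.
- Mitsunobu reaction of this alcohol with 6 (PPh3, diisopropyl azodicarboxylate, toluene, 0 °C) inverts the benzylic carbon and should give 4-fluoro-3-{[(1R,2R)-2-[(4-methoxybenzyl)oxy]-1-(3,4,5-trimethoxyphenyl)propyl]oxy}benzaldehyde F5.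
- DDQ in wet CH2Cl2 then frees the hydroxyl to give 7.

Because both stereocentres then derive from lactate and a stereospecific inversion, this detour would also serve if the enantiomeric excess from step 2 proved insufficient.

Step 4. The unprotected formyl group may be consumed under base (hydride transfer from the secondary alkoxide, Cannizzaro-type disproportionation), or the substitution may be slow enough for intermolecular etherification to compete. The fallback keeps the same O4–C4a closure but uses a cyano group as the para activator; it sets out from epoxide 5 and comes back at 8.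
- 5 is opened as in step 3 with commercial 4-fluoro-3-hydroxybenzonitrile (N#Cc1ccc(F)c(O)c1) to give 4-fluoro-3-{[(1R,2R)-2-hydroxy-1-(3,4,5-trimethoxyphenyl)propyl]oxy}benzonitrile F6.
- Cs2CO3 in DMSO (or NaH in DMF) should close the ring to (2R,3R)-3-methyl-2-(3,4,5-trimethoxyphenyl)-2,3-dihydro-1,4-benzodioxine-7-carbonitrile F7.
- Reduction with iBu2AlH in toluene at −78 °C and hydrolysis of the aldimine with aqueous HCl gives aldehyde 8.

Step 1. Z-selectivity may be lost through equilibration of the oxaphosphetane, and the E-alkene carried along would lead to the trans-epoxide and finally to the cis-benzodioxane. The fallback fixes the geometry by syn semi-hydrogenation of an alkyne; it sets out from aldehyde 1 and comes back at 4.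
- 1 is homologated with dimethyl (1-diazo-2-oxopropyl)phosphonate (K2CO3, MeOH, Ohira–Bestmann reaction) to 5-ethynyl-1,2,3-trimethoxybenzene F8.
- Deprotonation with nBuLi in THF at −78 °C and methylation with MeI gives 1,2,3-trimethoxy-5-(prop-1-yn-1-yl)benzene F9.
- Hydrogenation (H2, 1 atm) over Pd/CaCO3 poisoned with Pb(OAc)2 and quinoline (Lindlar conditions) should deliver the Z-alkene 4.

**Further compounds**
F1 | step 3 | methyl (R)-2-[(4-methoxybenzyl)oxy]propanoate | C[C@@H](OCc1ccc(OC)cc1)C(=O)OC
F2 | step 3 | (R)-N-methoxy-2-[(4-methoxybenzyl)oxy]-N-methylpropanamide | C[C@@H](OCc1ccc(OC)cc1)C(=O)N(C)OC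
F3 | step 3 | (R)-2-[(4-methoxybenzyl)oxy]-1-(3,4,5-trimethoxyphenyl)propan-1-one | C[C@@H](OCc1ccc(OC)cc1)C(=O)c1cc(OC)c(OC)c(OC)c1
F4 | step 3 | (1S,2R)-2-[(4-methoxybenzyl)oxy]-1-(3,4,5-trimethoxyphenyl)propan-1-ol | C[C@@H](OCc1ccc(OC)cc1)[C@@H](O)c1cc(OC)c(OC)c(OC)c1
F5 | step 3 | 4-fluoro-3-{[(1R,2R)-2-[(4-methoxybenzyl)oxy]-1-(3,4,5-trimethoxyphenyl)propyl]oxy}benzaldehyde | C[C@@H](OCc1ccc(OC)cc1)[C@H](Oc1cc(C=O)ccc1F)c1cc(OC)c(OC)c(OC)c1
F6 | step 4 | 4-fluoro-3-{[(1R,2R)-2-hydroxy-1-(3,4,5-trimethoxyphenyl)propyl]oxy}benzonitrile | N#Cc1ccc(F)c(O[C@H](c2cc(OC)c(OC)c(OC)c2)[C@@H](C)O)c1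
F7 | step 4 | (2R,3R)-3-methyl-2-(3,4,5-trimethoxyphenyl)-2,3-dihydro-1,4-benzodioxine-7-carbonitrile | N#Cc1ccc2c(c1)O[C@H](c1cc(OC)c(OC)c(OC)c1)[C@@H](C)O2
F8 | step 1 | 5-ethynyl-1,2,3-trimethoxybenzene | C#Cc1cc(OC)c(OC)c(OC)c1
F9 | step 1 | 1,2,3-trimethoxy-5-(prop-1-yn-1-yl)benzene | CC#Cc1cc(OC)c(OC)c(OC)c1
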